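A direct plan would join 3,4,5-trimethoxyphenol A1 and (R)-3-chloro-1-phenylpropan-1-ol A2 in a Mitsunobu reaction (aryl ether A3), turn the chloride by way of acetate and alcohol into aldehyde A4, let two molecules of A4 cyclise and dimerise under a Lewis acid to the symmetric hexamethyl ether A5, and at last cleave one 5-O-methyl group. Its weakest steps would be:
(a) the change of chloride into aldehyde: three steps that would add no skeletal bond and no stereocentre;
(b) the one-flask Friedel–Crafts closure and homo-etherification of A4: both pyran rings and both C4 centres would hang on cations that could also attack C8 or lose H3;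
(c) the final cleavage of one of six methyl ethers: only stoichiometry would stop it at one, and it would be run on the most precious material.

**Plan of the new route**
Cuts: the O5–allyl bond last; before it, in one operation, the bridge bond O–C4 and the O5–CH3 bond of the trimethoxy half, which leads to an alkoxide (later phenolic half) and an ortho-quinone methide (later trimethoxy half); both come from one cis-diol, and this from one flat flavone.
Feature behind the key step: in both halves ring C (O1, C2, C3, C4, C4a, C8a) is a γ-pyrone ring in reduced form, with phenyl on C2, oxygen on C4 and a 5,6,7-trioxygenated ring A, and both halves are 2S, so one commercial flavone can be dearomatised to serve twice.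
Feature behind the coupling: the unit HO–C5=C4a–C4–O is a salicyl alcohol; only a half with a free 5-OH can form a quinone methide under base, so structure, not stoichiometry, tells the halves apart.
Order of rings: both pyran rings are bought as pyrone rings and dearomatised first (three new C–H bonds, no C–C or C–O bond), no ring is closed anywhere, and the ether bridge is made last but one.
Weak steps gone: no chain is built and oxidised; the bridge is made under base between unlike partners, with no Friedel–Crafts closure and no free cation; no methyl ether is cleaved, since the one phenoxide set free by the coupling is methylated as it forms.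

Key step: step 1

Assumption: 1 is bought as mosloflavone; the carbene ligand enantiomer written in step 1 is taken to give the 2S series, and its mirror image would be used if the sense of induction on this substrate were the opposite.

Step 1
Reactants: 1 5-hydroxy-6,7-dimethoxyflavone (mosloflavone)
Product: 3 (2S,4S)-6,7-dimethoxy-2-phenylchromane-4,5-diol (2,4-cis), via (S)-5-hydroxy-6,7-dimethoxyflavanone 2 (not isolated)
Conditions: H2 (100 bar), [Ru(cod)(2-methylallyl)2] (5 mol %), 1,3-bis[(R)-1-(naphthalen-1-yl)ethyl]-4,5-dihydro-1H-imidazol-3-ium tetrafluoroborate (10 mol %), KOt-Bu (12 mol %; catalyst preformed in n-hexane, 70 °C), toluene, 40 °C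
Reagents that add atoms: none
Why: A ruthenium hydride that carries two chiral N-heterocyclic carbene ligands should add H2 first across C2=C3 of the γ-pyrone ring, on the enantioface chosen by the ligands, and then to the C4 carbonyl group of flavanone 2, so that the flat ring C becomes a dihydropyran with two stereocentres. The closest known reaction type is the asymmetric hydrogenation of flavones and chromones to cis-flavan-4-ols and chroman-4-ols with ruthenium–N-heterocyclic carbene catalysts. No ring is closed: ring C (O1, C2, C3, C4, C4a, C8a) is dearomatised, and rings A and B stay aromatic. C2 (S) is controlled by the catalyst; C4 (S, cis) is controlled by C2, because hydride reaches the carbonyl carbon along the axial line of the half-chair that holds the phenyl group equatorial, and this centre is only a place-holder, since both C4–O bonds of the target are made anew in steps 3 and 5. The step needs chemoselectivity for the pyrone over two benzene rings and no hydrogenolysis of the benzylic C4–O bond; the enone of ring C is the only non-benzenoid unsaturation of 1, and this catalyst type should stop at the benzylic alcohol. The C2 centre set here is the only stereocentre of the route that a reagent controls; through the two later trans-selective C4–O bond formations it fixes all four stereocentres of the target.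

Step 2
Reactants: 3 (2S,4S)-6,7-dimethoxy-2-phenylchromane-4,5-diol
Product: 4 (2S,4S)-5-(allyloxy)-6,7-dimethoxy-2-phenylchroman-4-ol
Conditions: allyl bromide (1.2 equiv), K2CO3 (1.5 equiv), acetone, rt
Reagents that add atoms: allyl bromide, C=CCBr
Why: Williamson ether synthesis in which carbonate deprotonates only the phenol, so that O5 is allylated chemoselectively beside the secondary hydroxyl group, the allyl ether being chosen because it survives base and can be removed at the end without acid or hydrogen; no stereocentre is touched.

Step 3
Reactants: 4 (2S,4S)-5-(allyloxy)-6,7-dimethoxy-2-phenylchroman-4-ol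
Product: 6 (2S,4R)-5-(allyloxy)-6,7-dimethoxy-2-phenylchroman-4-ol (2,4-trans), via trans-4-nitrobenzoate 5 (not isolated)
Conditions: 4-O2NC6H4CO2H (1.3 equiv), PPh3 (1.3 equiv), DIAD (1.3 equiv), THF, 0 °C → rt; then LiOH (3 equiv), THF–H2O, 0 °C → rt; work-up without acid
Reagents that add atoms: 4-nitrobenzoic acid, O=C(O)c1ccc(cc1)[N+](=O)[O-] (one of its oxygen atoms stays as the hydroxyl oxygen of 6)
Why: Mitsunobu esterification with inversion, in which 4-nitrobenzoate displaces the phosphonium-activated pseudoequatorial oxygen on C4 along the axial line (4S becomes 4R, trans to the 2-phenyl group, and an ion pair would be captured on the same side), followed by saponification, which returns the trans-alcohol whether the acyl–oxygen bond is cleaved or the ester ionises and takes up water axially.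

Step 4
Reactants: 3 (2S,4S)-6,7-dimethoxy-2-phenylchromane-4,5-diol
Product: 7 tert-butyl (2S,4S)-4-hydroxy-6,7-dimethoxy-2-phenylchroman-5-yl carbonate
Conditions: Boc2O (1.05 equiv), i-Pr2NEt (1.2 equiv), DMAP (2 mol %), CH2Cl2, −20 → 0 °C; neutral work-up, used within a day
Reagents that add atoms: di-tert-butyl dicarbonate, CC(C)(C)OC(=O)OC(=O)OC(C)(C)C
Why: Chemoselective O-acylation of the phenol by di-tert-butyl dicarbonate (aryl tert-butyl carbonate formation under nucleophilic catalysis), which stores the salicyl alcohol as a masked ortho-quinone methide, since neither a phenoxide nor a leaving group on C4 is present until a strong base moves the carbonate from O5 to O4; no stereocentre is touched.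

Step 5
Reactants: 6 (2S,4R)-5-(allyloxy)-6,7-dimethoxy-2-phenylchroman-4-ol; 7 tert-butyl (2S,4S)-4-hydroxy-6,7-dimethoxy-2-phenylchroman-5-yl carbonate
Product: 11 (2S,4R)-5-(allyloxy)-6,7-dimethoxy-2-phenyl-4-{[(2S,4R)-5,6,7-trimethoxy-2-phenylchroman-4-yl]oxy}chromane, via carbonate-shifted phenoxide 8 (not isolated), via ortho-quinone methide 9 (not isolated), via potassium phenoxide of the ether 10 (not isolated)
Conditions: 6 (1.0 equiv), KN(SiMe3)2 (1.3 equiv), THF, −78 °C; 7 (1.3 equiv) in THF added over 1 h, −78 → −20 °C; then MeI (5 equiv), DMF, 0 °C → rt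
Reagents that add atoms: iodomethane, CI
Why: Anionic generation of an ortho-quinone methide from an ortho-(tert-butoxycarbonyloxy)benzyl alcohol (alkoxide formation, O5-to-O4 carbonate shift to 8, loss of tert-butyl carbonate from the phenoxide to 9) followed by oxa-Michael addition of the potassium alkoxide of 6 to the exocyclic C4 of 9 along the axial line opposite the equatorial 2-phenyl group, which sets the new centre 4R (trans) and rearomatises ring A to phenoxide 10, and by Williamson methylation of 10 in the same flask, so that only the half that can form a quinone methide becomes the trimethoxy half and the bridge is made without acid or a free cation.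

Step 6
Reactants: 11 (2S,4R)-5-(allyloxy)-6,7-dimethoxy-2-phenyl-4-{[(2S,4R)-5,6,7-trimethoxy-2-phenylchroman-4-yl]oxy}chromane
Product: 12 beilschmieflavonoid B, (2S,4R)-6,7-dimethoxy-2-phenyl-4-{[(2S,4R)-5,6,7-trimethoxy-2-phenylchroman-4-yl]oxy}chroman-5-ol
Conditions: Pd(PPh3)4 (5 mol %), morpholine (5 equiv), THF, rt; chromatography on Et3N-deactivated silica
Reagents that add atoms: none
Why: Palladium-catalysed deallylation (Tsuji–Trost type), in which zerovalent palladium ionises the allyl aryl ether to a π-allyl complex that morpholine captures, under neutral conditions that should leave the acid-labile doubly benzylic ether bridge, the methyl ethers and all four stereocentres untouched.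

**Compound list**
1 | 5-hydroxy-6,7-dimethoxy-2-phenyl-4H-chromen-4-one (mosloflavone) | COc1cc2oc(-c3ccccc3)cc(=O)c2c(O)c1OC | starting material
2 | (S)-5-hydroxy-6,7-dimethoxy-2-phenylchroman-4-one (not isolated) | COc1cc2c(c(O)c1OC)C(=O)C[C@@H](c1ccccc1)O2 | intermediate
3 | (2S,4S)-6,7-dimethoxy-2-phenylchromane-4,5-diol (2,4-cis) | COc1cc2c(c(O)c1OC)[C@@H](O)C[C@@H](c1ccccc1)O2 | intermediate
4 | (2S,4S)-5-(allyloxy)-6,7-dimethoxy-2-phenylchroman-4-ol (2,4-cis) | COc1cc2c(c(OCC=C)c1OC)[C@@H](O)C[C@@H](c1ccccc1)O2 | intermediate
5 | (2S,4R)-5-(allyloxy)-6,7-dimethoxy-2-phenylchroman-4-yl 4-nitrobenzoate (not isolated) | COc1cc2c(c(OCC=C)c1OC)[C@H](OC(=O)c1ccc(cc1)[N+](=O)[O-])C[C@@H](c1ccccc1)O2 | intermediate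
6 | (2S,4R)-5-(allyloxy)-6,7-dimethoxy-2-phenylchroman-4-ol (2,4-trans) | COc1cc2c(c(OCC=C)c1OC)[C@H](O)C[C@@H](c1ccccc1)O2 | intermediate
7 | tert-butyl (2S,4S)-4-hydroxy-6,7-dimethoxy-2-phenylchroman-5-yl carbonate | COc1cc2c(c(OC(=O)OC(C)(C)C)c1OC)[C@@H](O)C[C@@H](c1ccccc1)O2 | intermediate
8 | potassium (2S,4S)-4-[(tert-butoxycarbonyl)oxy]-6,7-dimethoxy-2-phenylchroman-5-olate (not isolated) | [K+].COc1cc2c(c([O-])c1OC)[C@@H](OC(=O)OC(C)(C)C)C[C@@H](c1ccccc1)O2 | intermediate
9 | (2S)-6,7-dimethoxy-2-phenyl-2,3-dihydro-5H-chromen-5-one, ortho-quinone methide with C4=C4a and C5=O (not isolated) | O=C1C(OC)=C(OC)C=C2O[C@H](c3ccccc3)CC=C12 | intermediate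
10 | potassium (2S,4R)-4-{[(2S,4R)-5-(allyloxy)-6,7-dimethoxy-2-phenylchroman-4-yl]oxy}-6,7-dimethoxy-2-phenylchroman-5-olate (not isolated) | [K+].COc1cc2c(c(OCC=C)c1OC)[C@H](O[C@@H]1C[C@@H](c3ccccc3)Oc3cc(OC)c(OC)c([O-])c31)C[C@@H](c1ccccc1)O2 | intermediate
11 | (2S,4R)-5-(allyloxy)-6,7-dimethoxy-2-phenyl-4-{[(2S,4R)-5,6,7-trimethoxy-2-phenylchroman-4-yl]oxy}chromane | COc1cc2c(c(OCC=C)c1OC)[C@H](O[C@@H]1C[C@@H](c3ccccc3)Oc3cc(OC)c(OC)c(OC)c31)C[C@@H](c1ccccc1)O2 | intermediate
12 | beilschmieflavonoid B | COc1cc2c(c(O)c1OC)[C@H](O[C@@H]1C[C@@H](c3ccccc3)Oc3cc(OC)c(OC)c(OC)c31)C[C@@H](c1ccccc1)O2 | target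

Total step count: 6. Longest linear sequence: 5 steps (steps 1, 2, 3, 5, 6).

**Steps most likely to fail**

Step 5. The quinone methide 9 may lose a C3 proton under the basic conditions (tautomerisation to the flav-3-ene phenoxide), may be captured by tert-butoxide instead of the hindered alkoxide, or may add to other quinone methide units. The fallback gives up the anionic coupling for a cation with a defined leaving group; it sets out from 3 and 6 and comes back at 11. O-Methylation of the phenol of 3 (MeI, K2CO3, acetone) would give (2S,4S)-5,6,7-trimethoxy-2-phenylchroman-4-ol F1. Cl3CCN and catalytic DBU in CH2Cl2 at 0 °C would turn it into (2S,4S)-5,6,7-trimethoxy-2-phenylchroman-4-yl 2,2,2-trichloroacetimidate F2, used crude. F2 added slowly to 6 and TMSOTf (5 mol %) over 4 Å molecular sieves in CH2Cl2 at −78 °C, then Et3N, should give 11. The C4 cation (stabilised by O1, 5-OMe and 7-OMe) would be captured by O4 of 6 along the axial line, trans to the phenyl group, whatever the configuration of F2 at C4.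

Step 1. The chelating 5-hydroxy-4-oxo unit may slow or poison the catalyst, the reduction may halt at flavanone 2, or the facial selectivity at C2 may be poor. The fallback replaces enantioselective hydrogenation by a kinetic resolution; it sets out from 1 and comes back at 3. Transfer hydrogenation of the C2=C3 bond alone without a chiral catalyst (Pd/C, HCO2NH4, MeOH; the hydrogen-bonded carbonyl group should resist further reduction) would give racemic 5-hydroxy-6,7-dimethoxy-2-phenylchroman-4-one F3. Asymmetric transfer hydrogenation (RuCl(p-cymene)[(S,S)-TsDPEN], HCO2H–Et3N, EtOAc, rt) should reduce the S enantiomer to the cis-diol 3 and leave (R)-5-hydroxy-6,7-dimethoxy-2-phenylchroman-4-one F4, which is separated. The price is half of the material.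

Step 3. The activated benzylic alcohol may ionise and lose H3 (elimination to the flav-3-ene) instead of being substituted. In the fallback the trans configuration comes from addition to a planar C4 and not from inversion; it sets out from 7 and comes back at 6. KOH in THF–H2O at 0 °C would trigger the same carbonate shift and elimination as in step 5. Hydroxide or water should add to C4 of quinone methide 9 along the axial line to give (2S,4R)-6,7-dimethoxy-2-phenylchromane-4,5-diol F5 (2,4-trans). Allylation of its phenol as in step 2 would give 6.

**Further compounds**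
F1 | step 5 | (2S,4S)-5,6,7-trimethoxy-2-phenylchroman-4-ol (2,4-cis) | COc1cc2c(c(OC)c1OC)[C@@H](O)C[C@@H](c1ccccc1)O2
F2 | step 5 | (2S,4S)-5,6,7-trimethoxy-2-phenylchroman-4-yl 2,2,2-trichloroacetimidate | COc1cc2c(c(OC)c1OC)[C@@H](OC(=N)C(Cl)(Cl)Cl)C[C@@H](c1ccccc1)O2
F3 | step 1 | rac-5-hydroxy-6,7-dimethoxy-2-phenylchroman-4-one | COc1cc2c(c(O)c1OC)C(=O)CC(c1ccccc1)O2
F4 | step 1 | (R)-5-hydroxy-6,7-dimethoxy-2-phenylchroman-4-one | COc1cc2c(c(O)c1OC)C(=O)C[C@H](c1ccccc1)O2
F5 | step 3 | (2S,4R)-6,7-dimethoxy-2-phenylchromane-4,5-diol (2,4-trans) | COc1cc2c(c(O)c1OC)[C@H](O)C[C@@H](c1ccccc1)O2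
A1 | direct plan | 3,4,5-trimethoxyphenol | COc1cc(O)cc(OC)c1OC
A2 | direct plan | (R)-3-chloro-1-phenylpropan-1-ol | ClCC[C@H](c1ccccc1)O
A3 | direct plan | (S)-5-(3-chloro-1-phenylpropoxy)-1,2,3-trimethoxybenzene | ClCC[C@@H](c1ccccc1)Oc1cc(OC)c(OC)c(OC)c1
A4 | direct plan | (S)-3-phenyl-3-(3,4,5-trimethoxyphenoxy)propanal | O=CC[C@@H](c1ccccc1)Oc1cc(OC)c(OC)c(OC)c1
A5 | direct plan | bis[(2S,4R)-5,6,7-trimethoxy-2-phenylchroman-4-yl] ether | COc1cc2c(c(OC)c1OC)[C@H](O[C@@H]1C[C@@H](c3ccccc3)Oc3cc(OC)c(OC)c(OC)c31)C[C@@H](c1ccccc1)O2
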